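**Retrosynthetic overview**
1. Target ⇐ C2-selective angeloylation of an all-cis 1,2,3-triol ⇐ hydroxyl-directed dihydroxylation of the ring alkene; the oxirane (last ring) ⇐ catalyst-controlled epoxidation of the terminal 10,11-alkene.
2. Cyclohexene (the carbocycle) ⇐ C1–C6 bond by intramolecular carbonyl-ene closure of open-chain (2Z,6E)-4,8-bis(angeloyloxy)farnesal, the aldehyde-level counterpart of the neryl cation → bisabolyl cation step; the hydrogen transfer creates the 7(14)-methylene and frees C1-OH with both side-chain esters already in place.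
3. Z-enal ⇐ butenolide (temporary ring that locks the 2Z geometry and carries the C4 oxygen) ⇐ α-hydroxy ketone from enamine α-oxygenation of sulcatone.
4. C8 carbinol and prenyl terminus ⇐ allylic oxidation, asymmetric allylboration, cross-metathesis.
5. Ring order: butenolide (opened again) → cyclohexene → oxirane.

Assumption: the target is read as (1S,2S,3R,4S,6R,8S,10S) in bisabolane numbering (ring C1–C6, C7 bearing C14, chain C8–C13, C15 on C3), which is used for all late intermediates; "angelate" = (Z)-2-methylbut-2-enoate.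

**Step 1**
Reactants: 1 6-methylhept-5-en-2-one (sulcatone)
Product: 3 (S)-3-hydroxy-6-methylhept-5-en-2-one, via anilinooxy ketone 2 (not isolated)
Conditions: D-proline (20 mol%), PhNO (slow addition; 1 in 3-fold excess), DMSO, rt; then CuSO4·5H2O (30 mol%), MeOH, 0 °C
Reagents that add atoms: nitrosobenzene, O=Nc1ccccc1
Why: Proline-catalysed α-aminoxylation (nitroso aldol) goes through the more substituted enamine on the methylene side and is O-selective on the face directed by the carboxylic acid, so D-proline sets the future C4 as S, and divalent copper then cleaves the N–O bond without touching the stereocentre.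

**Step 2**
Reactants: 3 (S)-3-hydroxy-6-methylhept-5-en-2-one; 4 (triphenylphosphoranylidene)ketene
Product: 6 (S)-4-methyl-5-(3-methylbut-2-en-1-yl)furan-2(5H)-one, via acyl ylide 5 (not isolated)
Conditions: toluene, 110 °C
Reagents that add atoms: none
Why: The hydroxyl adds to the ketene ylide and the resulting acyl ylide closes on the neighbouring ketone by intramolecular Wittig olefination (Bestmann butenolide synthesis), which fixes the C2=C3 bond as Z under neutral conditions that leave C4 alone.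

**Step 3**
Reactants: 6 (S)-4-methyl-5-(3-methylbut-2-en-1-yl)furan-2(5H)-one
Product: 7 (S,E)-2-methyl-4-(3-methyl-5-oxo-2,5-dihydrofuran-2-yl)but-2-enal
Conditions: SeO2 (1.3 equiv), 1,4-dioxane/H2O 20:1, 80 °C
Reagents that add atoms: selenium dioxide, O=[Se]=O
Why: Riley allylic oxidation (ene reaction then 2,3-sigmatropic shift) attacks the E-methyl of the electron-rich prenyl group and carries it to the E-enal, while the electron-poor butenolide alkene is inert.

**Step 4**
Reactants: 7 (S,E)-2-methyl-4-(3-methyl-5-oxo-2,5-dihydrofuran-2-yl)but-2-enal; 8 (+)-B-allyldiisopinocampheylborane (from (+)-α-pinene)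
Product: 9 (S)-5-[(2E,4S)-4-hydroxy-3-methylhepta-2,6-dien-1-yl]-4-methylfuran-2(5H)-one
Conditions: Et2O, −78 °C; then H2O2, pH 7 phosphate buffer, MeOH, 0 °C → rt
Reagents that add atoms: none
Why: Brown asymmetric allylboration through a chair six-membered transition state delivers allyl to the Si face of the α-methyl enal under reagent control, giving the 8S carbinol, and the lactone does not react at −78 °C.

**Step 5**
Reactants: 9 (S)-5-[(2E,4S)-4-hydroxy-3-methylhepta-2,6-dien-1-yl]-4-methylfuran-2(5H)-one; 10 2-methylbut-2-ene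
Product: 11 (S)-5-[(2E,4S)-4-hydroxy-3,7-dimethylocta-2,6-dien-1-yl]-4-methylfuran-2(5H)-one
Conditions: second-generation Grubbs catalyst RuCl2(=CHPh)(H2IMes)(PCy3) (5 mol%), 10 as co-solvent, CH2Cl2, 40 °C
Reagents that add atoms: none
Why: Olefin cross-metathesis engages only the monosubstituted alkene and caps it as the prenyl group with loss of propene, since the trisubstituted and conjugated alkenes are not metathesis-active and no stereocentre is involved.

**Step 6**
Reactants: 11 (S)-5-[(2E,4S)-4-hydroxy-3,7-dimethylocta-2,6-dien-1-yl]-4-methylfuran-2(5H)-one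
Product: 12 (2Z,4S,6E,8S)-4,8-dihydroxy-N-methoxy-N,3,7,11-tetramethyldodeca-2,6,10-trienamide
Conditions: MeNH(OMe)·HCl, AlMe3, CH2Cl2, 0 °C → rt; KNaC4H4O6 (aq.); crude product used at once
Reagents that add atoms: N,O-dimethylhydroxylamine hydrochloride, CNOC.Cl
Why: Weinreb aminolysis with the aluminium amide opens the lactone to the hydroxy amide with the ring-fixed Z geometry retained, freeing the C4 hydroxyl while C1 stays at a level that can later be taken to the aldehyde.

**Step 7**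
Reactants: 12 (2Z,4S,6E,8S)-4,8-dihydroxy-N-methoxy-N,3,7,11-tetramethyldodeca-2,6,10-trienamide; 13 angelic anhydride
Product: 14 (2Z,4S,6E,8S)-1-[methoxy(methyl)amino]-3,7,11-trimethyl-1-oxododeca-2,6,10-triene-4,8-diyl diangelate
Conditions: LiN(SiMe3)2 (2.1 equiv), 13 (2.5 equiv), THF, −40 → 0 °C; NH4Cl (aq.)
Reagents that add atoms: none
Why: O-acylation of the two lithium alkoxides by the anhydride at low temperature, without an acyl-transfer catalyst, is the stereoconservative way to make angelates (no Z to E isomerisation), and the C4 alkoxide does not re-close onto the amide because an amide anion is a poor leaving group.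

**Step 8**
Reactants: 14 (2Z,4S,6E,8S)-1-[methoxy(methyl)amino]-3,7,11-trimethyl-1-oxododeca-2,6,10-triene-4,8-diyl diangelate
Product: 15 (2Z,4S,6E,8S)-3,7,11-trimethyl-1-oxododeca-2,6,10-triene-4,8-diyl diangelate [(2Z,6E)-4,8-bis(angeloyloxy)farnesal]
Conditions: Cp2Zr(H)Cl (1.5 equiv), THF, rt, 20 min; wet silica; used directly
Reagents that add atoms: none
Why: Schwartz-reagent amide reduction (hydrozirconation of the amide carbonyl to an N,O-zirconated hemiaminal that collapses to the aldehyde on work-up) tolerates esters and trisubstituted alkenes and keeps the Z-enal geometry.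

**Step 9**
Reactants: 15 (2Z,4S,6E,8S)-3,7,11-trimethyl-1-oxododeca-2,6,10-triene-4,8-diyl diangelate
Product: 16 (1R,4S,6R,8S)-1-hydroxybisabola-2,7(14),10-triene-4,8-diyl diangelate
Conditions: Me2AlCl (2 equiv), CH2Cl2, −78 → −40 °C; NaHCO3 (aq.)
Reagents that add atoms: none
Why: Type 1 intramolecular carbonyl-ene (Prins-type) cyclisation of the Lewis-acid-activated Z-enal forms C1–C6, and on a 6E alkene the C14 hydrogen can only reach the oxygen when that oxygen is axial and C7 equatorial, so the 7(14)-methylene and the cis C1-OH/side-chain relationship arise together, while the C4 angelate sits pseudoaxial to avoid allylic strain with the C3 methyl and so puts the side chain trans to it (1R,6R).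

**Step 10**
Reactants: 16 (1R,4S,6R,8S)-1-hydroxybisabola-2,7(14),10-triene-4,8-diyl diangelate
Product: 17 (1R,4S,6R,8S,10S)-10,11-epoxy-1-hydroxybisabola-2,7(14)-diene-4,8-diyl diangelate
Conditions: L-fructose-derived enantiomer of the Shi ketone (30 mol%), KHSO5 (Oxone, 2KHSO5·KHSO4·K2SO4; 1.4 equiv), K2CO3, Bu4NHSO4, MeCN/CH2(OMe)2/aq. Na2B4O7 buffer (pH 10.5), 0 °C
Reagents that add atoms: potassium peroxymonosulfate, [K+].[O-]S(=O)(=O)OO
Why: In the Shi epoxidation the chiral dioxirane attacks the most electron-rich, unhindered trisubstituted 10,11-alkene through a spiro transition state to give the 10S oxirane under catalyst control, whereas the ring alkene is deactivated by two allylic oxygens and the methylene and angelate alkenes are poor substrates.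

**Step 11**
Reactants: 17 (1R,4S,6R,8S,10S)-10,11-epoxy-1-hydroxybisabola-2,7(14)-diene-4,8-diyl diangelate
Product: 19 (1S,2S,3S,4S,6R,8S,10S)-10,11-epoxy-1,2,3-trihydroxybisabol-7(14)-ene-4,8-diyl diangelate, via osmate ester 18 (not isolated)
Conditions: OsO4 (1.05 equiv), Me2NCH2CH2NMe2 (TMEDA, 1.1 equiv), CH2Cl2, −78 °C; then H2NCH2CH2NH2, rt
Reagents that add atoms: osmium tetroxide, O=[Os](=O)(=O)=O
Why: In the Donohoe directed dihydroxylation the OsO4·TMEDA complex is hydrogen-bonded by the allylic C1-OH and adds to the ring alkene syn to it and anti to the C4 angelate, giving the all-cis 1,2,3-triol with C3-OH trans to the C4 ester.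

**Step 12**
Reactants: 19 (1S,2S,3S,4S,6R,8S,10S)-10,11-epoxy-1,2,3-trihydroxybisabol-7(14)-ene-4,8-diyl diangelate; 13 angelic anhydride
Product: 21 (1S,2S,3R,4S,6R,8S,10S)-10,11-epoxy-1,3-dihydroxybisabol-7(14)-ene-2,4,8-triyl triangelate (CNP0421750.2), via stannylene acetal 20 (not isolated)
Conditions: Bu2SnO (1.1 equiv), MeOH, 65 °C; evaporate; then 13 (1.1 equiv), THF, 0 °C → rt; H2O
Reagents that add atoms: none
Why: In this organotin-mediated regioselective acylation the dibutylstannylene acetal forms on the cis C1/C2 diol and activates its equatorial oxygen, so the anhydride esterifies C2 only and the axial C1-OH and tertiary C3-OH stay free.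

**Compound list**
1 | 6-methylhept-5-en-2-one (sulcatone) | CC(=O)CCC=C(C)C | starting material
2 | (S)-6-methyl-3-(phenylaminooxy)hept-5-en-2-one | CC(=O)[C@@H](ONc1ccccc1)CC=C(C)C | intermediate (not isolated)
3 | (S)-3-hydroxy-6-methylhept-5-en-2-one | CC(=O)[C@@H](O)CC=C(C)C | intermediate
4 | (triphenylphosphoranylidene)ketene (Bestmann ylide) | O=C=C=P(c1ccccc1)(c1ccccc1)c1ccccc1 | starting material
5 | (S)-6-methyl-2-oxohept-5-en-3-yl (triphenylphosphoranylidene)acetate | CC(=O)[C@@H](OC(=O)C=P(c1ccccc1)(c1ccccc1)c1ccccc1)CC=C(C)C | intermediate (not isolated)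
6 | (S)-4-methyl-5-(3-methylbut-2-en-1-yl)furan-2(5H)-one | CC1=CC(=O)O[C@H]1CC=C(C)C | intermediate
7 | (S,E)-2-methyl-4-(3-methyl-5-oxo-2,5-dihydrofuran-2-yl)but-2-enal | CC1=CC(=O)O[C@H]1C/C=C(\C)C=O | intermediate
8 | (+)-B-allyldiisopinocampheylborane, from (+)-α-pinene | C=CCB([C@@H]1C[C@@H]2C[C@H]([C@H]1C)C2(C)C)[C@@H]1C[C@@H]2C[C@H]([C@H]1C)C2(C)C | starting material
9 | (S)-5-[(2E,4S)-4-hydroxy-3-methylhepta-2,6-dien-1-yl]-4-methylfuran-2(5H)-one | CC1=CC(=O)O[C@H]1C/C=C(\C)[C@@H](O)CC=C | intermediate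
10 | 2-methylbut-2-ene | CC=C(C)C | starting material
11 | (S)-5-[(2E,4S)-4-hydroxy-3,7-dimethylocta-2,6-dien-1-yl]-4-methylfuran-2(5H)-one | CC1=CC(=O)O[C@H]1C/C=C(\C)[C@@H](O)CC=C(C)C | intermediate
12 | (2Z,4S,6E,8S)-4,8-dihydroxy-N-methoxy-N,3,7,11-tetramethyldodeca-2,6,10-trienamide | CON(C)C(=O)/C=C(/C)[C@@H](O)C/C=C(\C)[C@@H](O)CC=C(C)C | intermediate
13 | angelic anhydride, (Z)-2-methylbut-2-enoic anhydride | C/C=C(/C)C(=O)OC(=O)/C(C)=C\C | starting material
14 | (2Z,4S,6E,8S)-1-[methoxy(methyl)amino]-3,7,11-trimethyl-1-oxododeca-2,6,10-triene-4,8-diyl diangelate | CON(C)C(=O)/C=C(/C)[C@@H](OC(=O)/C(C)=C\C)C/C=C(\C)[C@@H](OC(=O)/C(C)=C\C)CC=C(C)C | intermediate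
15 | (2Z,4S,6E,8S)-3,7,11-trimethyl-1-oxododeca-2,6,10-triene-4,8-diyl diangelate | O=C/C=C(/C)[C@@H](OC(=O)/C(C)=C\C)C/C=C(\C)[C@@H](OC(=O)/C(C)=C\C)CC=C(C)C | intermediate
16 | (1R,4S,6R,8S)-1-hydroxybisabola-2,7(14),10-triene-4,8-diyl diangelate (3-methylcyclohex-2-en-1-ol with 4-angeloyloxy trans and the 6-[(3S)-3-angeloyloxy-6-methylhepta-1,5-dien-2-yl] group cis to OH) | C=C([C@H](CC=C(C)C)OC(=O)/C(C)=C\C)[C@H]1C[C@H](OC(=O)/C(C)=C\C)C(C)=C[C@H]1O | intermediate
17 | (1R,4S,6R,8S,10S)-10,11-epoxy-1-hydroxybisabola-2,7(14)-diene-4,8-diyl diangelate | C=C([C@H](C[C@@H]1OC1(C)C)OC(=O)/C(C)=C\C)[C@H]1C[C@H](OC(=O)/C(C)=C\C)C(C)=C[C@H]1O | intermediate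
18 | cyclic 2,3-osmate ester of 17 (hexavalent osmium) with bound TMEDA | C=C([C@H](C[C@@H]1OC1(C)C)OC(=O)/C(C)=C\C)[C@H]1C[C@H](OC(=O)/C(C)=C\C)[C@@](C)(O2)[C@@H](O[Os]2(=O)=O)[C@H]1O.CN(C)CCN(C)C | intermediate (not isolated)
19 | (1S,2S,3S,4S,6R,8S,10S)-10,11-epoxy-1,2,3-trihydroxybisabol-7(14)-ene-4,8-diyl diangelate | C=C([C@H](C[C@@H]1OC1(C)C)OC(=O)/C(C)=C\C)[C@H]1C[C@H](OC(=O)/C(C)=C\C)[C@@](C)(O)[C@@H](O)[C@H]1O | intermediate
20 | 1,2-O-dibutylstannylene acetal of 19 | C=C([C@H](C[C@@H]1OC1(C)C)OC(=O)/C(C)=C\C)[C@H]1C[C@H](OC(=O)/C(C)=C\C)[C@@](C)(O)[C@@H](O2)[C@H]1O[Sn]2(CCCC)CCCC | intermediate (not isolated)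
21 | (1S,2S,3R,4S,6R,8S,10S)-10,11-epoxy-1,3-dihydroxybisabol-7(14)-ene-2,4,8-triyl triangelate (CNP0421750.2) | C=C([C@H](C[C@@H]1OC1(C)C)OC(=O)/C(C)=C\C)[C@H]1C[C@H](OC(=O)/C(C)=C\C)[C@@](C)(O)[C@@H](OC(=O)/C(C)=C\C)[C@H]1O | target

**Totals**
Total step count: 12. Longest linear sequence: 12 steps (from 1).

**Steps most likely to fail**

Step 9 (ene cyclisation). The ene component is deactivated by the allylic C8 ester. A stepwise Prins pathway could let that ester trap the C7 cation, or could close the ring with the oxygen equatorial. The fallback sets out from 15 and comes back at 16, and sets C1 by reduction instead of in the cyclisation. If ring closure delivers mainly the C1 epimer (1S,4S,6R,8S)-1-hydroxybisabola-2,7(14),10-triene-4,8-diyl diangelate F1, the crude carbinol mixture is oxidised with MnO2 in CH2Cl2 to the enone (4S,6R,8S)-1-oxobisabola-2,7(14),10-triene-4,8-diyl diangelate F2. LiBH(s-Bu)3 in THF at −78 °C then attacks from the equatorial direction, anti to the C6 substituent, and gives the axial, cis alcohol 16.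

Step 6 (lactone opening; the Z-γ-hydroxy amide can re-lactonise before or during step 7). The fallback sets out from 11 and comes back at 15, and avoids any acyl group at C1. i-Bu2AlH (4 equiv, CH2Cl2, −78 → 0 °C) reduces the butenolide to (2Z,4S,6E,8S)-3,7,11-trimethyldodeca-2,6,10-triene-1,4,8-triol F3. Et3SiCl and imidazole at −78 °C silylate only the primary allylic hydroxyl, giving (2Z,4S,6E,8S)-3,7,11-trimethyl-1-(triethylsilyloxy)dodeca-2,6,10-triene-4,8-diol F4. LiN(SiMe3)2 and 13 give (2Z,4S,6E,8S)-3,7,11-trimethyl-1-(triethylsilyloxy)dodeca-2,6,10-triene-4,8-diyl diangelate F5. Swern conditions ((COCl)2, DMSO, Et3N, −78 → −30 °C) then oxidise the primary triethylsilyl ether directly to the Z-enal 15.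

Step 12 (regioselective esterification of C2-OH beside C1-OH). The fallback sets out from 19 and comes back at 21, and masks the two hydroxyls that must stay free. t-Bu2Si(OTf)2 and 2,6-lutidine bridge the syn-diaxial C1 and C3 hydroxyls as a six-membered silylene, giving (1S,2S,3S,4S,6R,8S,10S)-1,3-O-(di-tert-butylsilanediyl)-10,11-epoxy-2-hydroxybisabol-7(14)-ene-4,8-diyl diangelate F6. LiN(SiMe3)2 and 13 acylate the only free hydroxyl to give (1S,2S,3R,4S,6R,8S,10S)-1,3-O-(di-tert-butylsilanediyl)-10,11-epoxybisabol-7(14)-ene-2,4,8-triyl triangelate F7. Bu4NF buffered with AcOH in THF removes the silylene and gives 21.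

**Further compounds**
F1 | step 9 | (1S,4S,6R,8S)-1-hydroxybisabola-2,7(14),10-triene-4,8-diyl diangelate | C=C([C@H](CC=C(C)C)OC(=O)/C(C)=C\C)[C@H]1C[C@H](OC(=O)/C(C)=C\C)C(C)=C[C@@H]1O
F2 | step 9 | (4S,6R,8S)-1-oxobisabola-2,7(14),10-triene-4,8-diyl diangelate | C=C([C@H](CC=C(C)C)OC(=O)/C(C)=C\C)[C@H]1C[C@H](OC(=O)/C(C)=C\C)C(C)=CC1=O
F3 | step 6 | (2Z,4S,6E,8S)-3,7,11-trimethyldodeca-2,6,10-triene-1,4,8-triol | OC/C=C(/C)[C@@H](O)C/C=C(\C)[C@@H](O)CC=C(C)C
F4 | step 6 | (2Z,4S,6E,8S)-3,7,11-trimethyl-1-(triethylsilyloxy)dodeca-2,6,10-triene-4,8-diol | CC[Si](CC)(CC)OC/C=C(/C)[C@@H](O)C/C=C(\C)[C@@H](O)CC=C(C)C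
F5 | step 6 | (2Z,4S,6E,8S)-3,7,11-trimethyl-1-(triethylsilyloxy)dodeca-2,6,10-triene-4,8-diyl diangelate | CC[Si](CC)(CC)OC/C=C(/C)[C@@H](OC(=O)/C(C)=C\C)C/C=C(\C)[C@@H](OC(=O)/C(C)=C\C)CC=C(C)C
F6 | step 12 | (1S,2S,3S,4S,6R,8S,10S)-1,3-O-(di-tert-butylsilanediyl)-10,11-epoxy-2-hydroxybisabol-7(14)-ene-4,8-diyl diangelate | C=C([C@H](C[C@@H]1OC1(C)C)OC(=O)/C(C)=C\C)[C@H]1C[C@H](OC(=O)/C(C)=C\C)[C@@](C)(O2)[C@@H](O)[C@H]1O[Si]2(C(C)(C)C)C(C)(C)C
F7 | step 12 | (1S,2S,3R,4S,6R,8S,10S)-1,3-O-(di-tert-butylsilanediyl)-10,11-epoxybisabol-7(14)-ene-2,4,8-triyl triangelate | C=C([C@H](C[C@@H]1OC1(C)C)OC(=O)/C(C)=C\C)[C@H]1C[C@H](OC(=O)/C(C)=C\C)[C@@](C)(O2)[C@@H](OC(=O)/C(C)=C\C)[C@H]1O[Si]2(C(C)(C)C)C(C)(C)C
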